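**Strategy.** Ring C is disconnected at the O1–C8a bond. Ring A carries oxygens at C5 and C8 in a para relationship around the C6/C7 methoxy pair, so it is a masked 2,3-dimethoxy-1,4-benzoquinone whose only C–H carbon is the future C8a. Anodic oxidation of an acylhydroquinone β-diketone unmasks that quinone, and the enol oxygen of the side chain (future O1) adds to the free quinone carbon, closing the pyranone and fixing the 5,6,7,8-oxygenation pattern in one operation. The precursor is the open 1,3-diketone joining a 2,5-dihydroxy-3,4-dimethoxyphenyl ketone to an O-benzyl-isovanilloyl unit; methylation and hydrogenolysis finish the synthesis.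

Key step: step 5

Remark: the target has no stereocentre, so the structure drawn is its only stereoisomer and no stereocontrol is needed.
Remark: 3-benzyloxy-4-methoxybenzoic acid (5) is taken as a catalogue compound, which avoids a separate benzylation of isovanillic acid.

Step 1
Reactants: 1 1,2,3,4-tetramethoxybenzene
Product: 2 2,3-dimethoxy-1,4-benzoquinone
Conditions: CAN (2.5 equiv), MeCN–H2O 2:1, 0 °C to rt
Reagents that add atoms: water, O
Why: Oxidative demethylation of a para-dimethoxyarene with cerium(IV); the C1/C4 methoxy groups are the only para pair, water attacks the ring carbons of the radical cation and methanol leaves, so the p-quinone should form.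

Step 2
Reactants: 2 2,3-dimethoxy-1,4-benzoquinone; 3 acetaldehyde
Product: 4 1-(2,5-dihydroxy-3,4-dimethoxyphenyl)ethanone
Conditions: MeCHO (5 equiv), hν (Pyrex-filtered Hg lamp or 420 nm LEDs), t-BuOH–acetone 3:1, rt, Ar
Reagents that add atoms: none
Why: Photo-Friedel–Crafts acylation of a quinone: the excited quinone abstracts the formyl hydrogen, the acyl radical recombines at a ring carbon (the two free positions of 2 are equivalent) and tautomerisation should give the acylhydroquinone.

Step 3
Reactants: 5 3-benzyloxy-4-methoxybenzoic acid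
Product: 6 3-benzyloxy-4-methoxybenzoyl chloride
Conditions: (COCl)2 (1.3 equiv), cat. DMF, CH2Cl2, 0 °C to rt; evaporate, use crude
Reagents that add atoms: oxalyl chloride, ClC(=O)C(=O)Cl
Why: Vilsmeier-catalysed conversion of a carboxylic acid into its chloride; the benzyl and methyl aryl ethers are inert to these conditions.

Step 4
Reactants: 4 1-(2,5-dihydroxy-3,4-dimethoxyphenyl)ethanone; 6 3-benzyloxy-4-methoxybenzoyl chloride
Product: 7 1-(3-benzyloxy-4-methoxyphenyl)-3-(2,5-dihydroxy-3,4-dimethoxyphenyl)propane-1,3-dione
Conditions: LiHMDS (4.2 equiv), THF, −78 to −10 °C, Ar; then 6 (1.0 equiv), −78 °C to rt; cold 1 M HCl to pH 4–5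
Reagents that add atoms: none
Why: Claisen-type C-acylation of a lithium polyanion (two phenoxides plus the ketone enolate), in which the enolate carbon is the most nucleophilic site and the fourth equivalent of base ties up the more acidic β-diketone as it forms, so that a second acylation should not occur.

Step 5
Reactants: 7 1-(3-benzyloxy-4-methoxyphenyl)-3-(2,5-dihydroxy-3,4-dimethoxyphenyl)propane-1,3-dione
Product: 10 2-(3-benzyloxy-4-methoxyphenyl)-5,8-dihydroxy-6,7-dimethoxychromen-4-one, via acylquinone 8 (not isolated), via flavone-5,8-quinone 9 (not isolated)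
Conditions: divided cell (glass frit), graphite-felt anode, Pt cathode, ca. +0.5 V vs Ag/AgCl (set from the CV of 7), MeCN–0.2 M aq. K-phosphate pH 7 (1:1), 5 mM, Ar, rt, to ca. 4 F/mol; then Na2S2O4 (3 equiv), rt
Reagents that add atoms: none
Why: Proposed new method: the hydroquinone ring of 7 should give up two electrons and two protons at a carbon anode far below the potential at which the benzyloxy-methoxyarene or the enol reacts, giving acylquinone 8, whose single ring C–H carbon (future C8a) is β to both the ring carbonyl at future C5 and the side-chain ketone at future C4. The enol(ate) oxygen on the aryl-bearing carbon of the side chain then adds to that carbon in a 6-endo-trig oxa-Michael closure (O1–C8a, ring C) and enolisation re-aromatises ring A to hydroquinone 10; since 10 is more electron-rich than 7 it is expected to be oxidised on at the same potential to quinone 9, which has no free ring position left, so the electrolysis is run to completion and dithionite returns 9 to 10 in the same pot. The closest known reaction types are the anodic oxidation of catechols and hydroquinones with in situ intermolecular Michael trapping by 1,3-dicarbonyl compounds, and the addition of nucleophiles to 2-acyl-1,4-benzoquinones at the carbon next to the acyl group. No stereocentre is formed. The step needs closure onto the quinone C–H carbon and not acid-catalysed cyclodehydration through the hydroxyl ortho to the ketone, which would give the 6-hydroxy-7,8-dimethoxy isomer: the pH 7 buffer takes up the anodic protons, and once oxidised that hydroxyl is a quinone carbonyl and no longer a nucleophile, while its reversible hemiketal with the enol has no way forward. High dilution is relied on to suppress intermolecular C-addition of the diketone to 8.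

Step 6
Reactants: 10 2-(3-benzyloxy-4-methoxyphenyl)-5,8-dihydroxy-6,7-dimethoxychromen-4-one
Product: 11 2-(3-benzyloxy-4-methoxyphenyl)-5,6,7,8-tetramethoxychromen-4-one
Conditions: Me2SO4 (4 equiv), K2CO3 (6 equiv), acetone, reflux, Ar
Reagents that add atoms: dimethyl sulfate, COS(=O)(=O)OC
Why: Williamson O-methylation of both phenols; the C8 hydroxyl should react readily and the chelated C5 hydroxyl on prolonged reflux with excess reagent, while argon keeps the hydroquinone from re-oxidising and the benzyl ether keeps the 3'-oxygen out of the reaction.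

Step 7
Reactants: 11 2-(3-benzyloxy-4-methoxyphenyl)-5,6,7,8-tetramethoxychromen-4-one
Product: 12 3'-demethylnobiletin, 2-(3-hydroxy-4-methoxyphenyl)-5,6,7,8-tetramethoxychromen-4-one
Conditions: H2 (1 atm), 10% Pd/C, EtOAc–MeOH 1:1, rt
Reagents that add atoms: none
Why: Catalytic hydrogenolysis of a benzyl aryl ether; the methyl ethers are inert and the chromone double bond should survive if the reaction is stopped after one equivalent of hydrogen.

**Compound list**

1 | 1,2,3,4-tetramethoxybenzene | COc1ccc(OC)c(OC)c1OC | starting material
2 | 2,3-dimethoxy-1,4-benzoquinone | COC1=C(OC)C(=O)C=CC1=O | intermediate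
3 | acetaldehyde | CC=O | starting material
4 | 1-(2,5-dihydroxy-3,4-dimethoxyphenyl)ethanone | CC(=O)c1cc(O)c(OC)c(OC)c1O | intermediate
5 | 3-benzyloxy-4-methoxybenzoic acid | COc1ccc(C(=O)O)cc1OCc1ccccc1 | starting material
6 | 3-benzyloxy-4-methoxybenzoyl chloride | COc1ccc(C(Cl)=O)cc1OCc1ccccc1 | intermediate
7 | 1-(3-benzyloxy-4-methoxyphenyl)-3-(2,5-dihydroxy-3,4-dimethoxyphenyl)propane-1,3-dione | COc1ccc(C(=O)CC(=O)c2cc(O)c(OC)c(OC)c2O)cc1OCc1ccccc1 | intermediate
8 | 1-(3-benzyloxy-4-methoxyphenyl)-3-(4,5-dimethoxy-3,6-dioxocyclohexa-1,4-dien-1-yl)propane-1,3-dione (acylquinone) | COc1ccc(C(=O)CC(=O)C2=CC(=O)C(OC)=C(OC)C2=O)cc1OCc1ccccc1 | intermediate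
9 | 2-(3-benzyloxy-4-methoxyphenyl)-6,7-dimethoxychromene-4,5,8-trione (flavone-5,8-quinone) | COc1ccc(C2=CC(=O)C3=C(O2)C(=O)C(OC)=C(OC)C3=O)cc1OCc1ccccc1 | intermediate
10 | 2-(3-benzyloxy-4-methoxyphenyl)-5,8-dihydroxy-6,7-dimethoxychromen-4-one | COc1ccc(-c2cc(=O)c3c(O)c(OC)c(OC)c(O)c3o2)cc1OCc1ccccc1 | intermediate
11 | 2-(3-benzyloxy-4-methoxyphenyl)-5,6,7,8-tetramethoxychromen-4-one | COc1ccc(-c2cc(=O)c3c(OC)c(OC)c(OC)c(OC)c3o2)cc1OCc1ccccc1 | intermediate
12 | 3'-demethylnobiletin, 2-(3-hydroxy-4-methoxyphenyl)-5,6,7,8-tetramethoxychromen-4-one | COc1ccc(-c2cc(=O)c3c(OC)c(OC)c(OC)c(OC)c3o2)cc1O | target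

**Step count.** Total: 7 steps. Longest linear sequence: 6 steps (steps 1, 2, 4, 5, 6, 7).

**Steps most likely to fail**

1. Step 5 (proposed new method). The acylquinone may be intercepted before it cyclises, by intermolecular C-addition of the diketone of a second molecule or by conjugate hydration from the aqueous electrolyte. The quinone-fused pyranone may also be opened by solvent during the exhaustive electrolysis. The fallback uses known chemistry only, sets out from 1 (with acid chloride 6) and rejoins the route at 11.
   - Tetramethoxybenzene 1 is lithiated ortho to a methoxy group (n-BuLi, TMEDA, THF, 0 °C), borylated with B(OMe)3 and oxidised (H2O2, NaOH) in one pot to 2,3,4,5-tetramethoxyphenol F1.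
   - Friedel–Crafts/Fries-type acetylation at its only free ring position (AcOH, BF3·OEt2, 85 °C) gives 1-(2-hydroxy-3,4,5,6-tetramethoxyphenyl)ethanone F2.
   - The dianion of F2 (LiHMDS, 3 equiv, THF, −78 °C) is C-acylated with 6 to give 1-(3-benzyloxy-4-methoxyphenyl)-3-(2-hydroxy-3,4,5,6-tetramethoxyphenyl)propane-1,3-dione F3.
   - Acid cyclodehydration through the only ortho hydroxyl (p-TsOH, toluene, reflux) delivers 11, which goes on to step 7.

2. Step 2. Hydrogen abstraction by the excited quinone may not be followed by C–C recombination, giving net photoreduction of 2. Redox exchange between the acylhydroquinone formed and unreacted quinone may also erode the product. The fallback sets out from 2 and rejoins at 4.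
   - Reduction with aqueous Na2S2O4 gives 2,3-dimethoxybenzene-1,4-diol F4.
   - Acetylation ortho to a hydroxyl (AcOH, BF3·OEt2, 90 °C; both free positions are equivalent) gives 4.

3. Step 4. Acylation may take place on the phenoxide oxygens instead of the enolate carbon, or the electron-rich polyanion may be oxidised by traces of air before it is acylated. The fallback is a Baker–Venkataraman sequence from 4 and 6 that rejoins at 7.
   - Both hydroxyls are esterified (6, 2.2 equiv, pyridine, 0 °C to rt) to give 2-acetyl-5,6-dimethoxy-1,4-phenylene bis(3-benzyloxy-4-methoxybenzoate) F5.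
   - Base (KOtBu, THF, 0 °C) moves the ortho aroyl group onto the acetyl carbon to give 3-[3-(3-benzyloxy-4-methoxyphenyl)-3-oxopropanoyl]-4-hydroxy-5,6-dimethoxyphenyl 3-benzyloxy-4-methoxybenzoate F6.
   - Mild saponification of the remaining aryl ester (LiOH, THF–H2O, 0 °C, Ar) gives 7.

**Further compounds**

F1 | step 5 | 2,3,4,5-tetramethoxyphenol | COc1cc(O)c(OC)c(OC)c1OC
F2 | step 5 | 1-(2-hydroxy-3,4,5,6-tetramethoxyphenyl)ethanone | CC(=O)c1c(O)c(OC)c(OC)c(OC)c1OC
F3 | step 5 | 1-(3-benzyloxy-4-methoxyphenyl)-3-(2-hydroxy-3,4,5,6-tetramethoxyphenyl)propane-1,3-dione | COc1ccc(C(=O)CC(=O)c2c(O)c(OC)c(OC)c(OC)c2OC)cc1OCc1ccccc1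
F4 | step 2 | 2,3-dimethoxybenzene-1,4-diol | COc1c(O)ccc(O)c1OC
F5 | step 4 | 2-acetyl-5,6-dimethoxy-1,4-phenylene bis(3-benzyloxy-4-methoxybenzoate) | CC(=O)c1cc(OC(=O)c2ccc(OC)c(OCc3ccccc3)c2)c(OC)c(OC)c1OC(=O)c1ccc(OC)c(OCc2ccccc2)c1
F6 | step 4 | 3-[3-(3-benzyloxy-4-methoxyphenyl)-3-oxopropanoyl]-4-hydroxy-5,6-dimethoxyphenyl 3-benzyloxy-4-methoxybenzoate | COc1ccc(C(=O)CC(=O)c2cc(OC(=O)c3ccc(OC)c(OCc4ccccc4)c3)c(OC)c(OC)c2O)cc1OCc1ccccc1
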